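The amounts of target and isomer in the earlier runs were small, so I worked in fractions of the substrate charged and asked what fraction of target plus isomer was still left as target.

| setting | south | east | north | south-east | winter | autumn | midnight |
|---|---|---|---|---|---|---|---|
| substrate | 0.050 M | 0.034 M | 0.075 M | 0.050 M | 0.050 M (fed, over 25 min) | 0.050 M | 0.050 M |
| partner A | 0.040 M | 0.040 M | 0.040 M | 0.040 M | 0.0400 M | 0.0400 M | 0.0400 M (fed, over 25 min) |
| partner B | 0.050 M | 0.050 M | 0.050 M | 0.025 M | 0.0500 M | 0.0500 M | 0.0500 M |
| remark | run made earlier | run made earlier | run made earlier | run made earlier | all else is in the flask from the start; the feed brings no volume worth counting | everything together at the start | all else is in the flask from the start; the feed brings no volume worth counting |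
| time |  |  |  |  | 40 min | 40 min | 40 min |

| run | time / min | target / % | isomer of the product / % |
|---|---|---|---|
| south | 2.00 | 1.3 | 1.6 |
| south | 6.00 | 5.2 | 1.5 |
| south | 12.0 | 5.6 | 0 |
| south | 15.0 | 6.2 | 3.1 |
| south | 25.0 | 7.1 | 6.2 |
| east | 2.00 | 2.7 | 0 |
| east | 6.00 | 11.4 | 3.0 |
| east | 12.0 | 19.3 | 8.5 |
| east | 15.0 | 17.1 | 8.3 |
| east | 25.0 | 20.9 | 12.1 |
| north | 5.00 | 1.9 | 0.4 |
| north | 10.0 | 1.6 | 1.5 |
| north | 15.0 | 0.2 | 0 |
| north | 20.0 | 3.1 | 1.6 |
| north | 25.0 | 2.4 | 1.5 |
| south-east | 5.00 | 0.7 | 0.9 |
| south-east | 10.0 | 3.8 | 0.2 |
| south-east | 15.0 | 2.1 | 0.5 |
| south-east | 20.0 | 0 | 1.2 |
| south-east | 25.0 | 3.2 | 0 |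

(standard deviation of a reading: 1 percentage point)

- the numbers in the tables scatter by 1 percentage point (one standard deviation)
- a reading or a percentage of target counts all its forms, free or not

- the flask that comes out highest in share of target in target plus isomer of the product, or "all alike" when all lie within 1.5 percentage points (winter / autumn / midnight / all alike)
- share of target in target plus isomer of the product at the end, winter
- share of target in target plus isomer of the product at the end, autumn
- share of target in target plus isomer of the product at the end, midnight

For the bound from below, I pooled the south and east readings at 15.0 min and 25.0 min, which gave 63.3%. I called this the settled share, the fraction of free target plus isomer that is target once the two stand in balance, which is the thermodynamic limit of that pair, here taken as a reading from those pooled values. If isomer comes from target and the pair has reached balance, this share holds for the free pair, and any target held in a bound form lifts a flask's counted share above this floor.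

For the bound from above, fresh target would stand at 100 percent. I tightened that to the east reading at 6.00 min, 79.2%, taking the target at 40 min to be older than the target in that reading. My bracket was therefore 16 percentage points wide, more than the margin, so it named no flask.

The forecast chose midnight, with 40% for winter, 50% for autumn and 62% for midnight, on the ground that “share therefore depends on the mean age of target”. Its winter and autumn figures lay below my floor, and its midnight figure lay beside it.

The flasks gave 71.4% for winter, 64.5% for autumn and 63.1% for midnight, so winter stood highest.

    open intermediate + second intermediate → target (k = 0.0512 M⁻¹ s⁻¹)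
    target ⇌ isomer of the product (K = 0.600, k = 0.00205 s⁻¹)
    partner B + partner A → second intermediate (k = 0.165 M⁻¹ s⁻¹)
    substrate + target ⇌ idle adduct, settled at all times (K = 14.8 M⁻¹)
    substrate + partner B → open intermediate (k = 2.26 M⁻¹ s⁻¹)
    2 second intermediate → homo product (k = 0.0200 M⁻¹ s⁻¹)

Winter ended with 58.8% of its substrate unused and idle adduct at 10.2%, a percentage in which each adduct counts as two, so half of it is target. Winter's isomer, 6.77%, with the settled share gives free target of 11.7%, and adding the bound target gives a share of 71.3%. In the winter neighbour with 0.020 M of substrate, isomer at 15.1% and idle adduct at 4.54% give 65.2% the same way, and that flask stood at 65.7%.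

The earlier runs and the new flask come from a simulation for substances that don't exist, noise included.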